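**Remark on the chemistry:** compounds 2, 5 and 10 and the enolates 4 and 9 are drawn as single keto or enolate forms although each is expected as a mixture of tautomers and, where C6 and C8 are sp3, of epimers, which has no consequence because both carbons become aromatic in step 5; chain atoms are named throughout by the flavone positions they become (ester carbon = C8a, methoxy-bearing carbons = C8 and C6, ketone carbons = C7, C5 and C4, doubly activated methylene = C4a, alkene = C3=C2).

## Analysis of the target

The target is a flavone in which a benzene ring A is fused to a 4-pyranone ring C and a 2,3-dimethoxyphenyl ring B sits on C2. It has no stereocentre and no stereogenic double bond, so the problem is one of constitution only. Ring A is fully substituted, with OH on C5, OMe on C6, OH on C7, OMe on C8 and the ring oxygen O1 on C8a, and C4a is its only carbon without oxygen. This pentaoxygenated ring is electron-rich and is easily oxidised as its phenolate in air, the C5 hydroxyl is chelated to the C4 carbonyl, the C7 hydroxyl is a vinylogous acid, and the four aryl methyl ethers are open to Lewis-acid cleavage. The difficulty is the alternating OH/OMe pattern on four contiguous carbons, because a route from a preformed arene has to tell C5 and C7 from C6 and C8 and from ring B by selective alkylation, dealkylation or protection. The strategy rests on reading ring A from C8a round to C4a as an acylphloroglucinol which, opened between C4a and C8a, is a linear chain C8a (ester), C8 (CH–OMe), C7 (C=O), C6 (CH–OMe), C5 (C=O), C4a (CH2), C4 (C=O), C3=C2, ring B, with a ketone wherever the target has OH and an α-methoxy carbon wherever it has OMe. The acylphloroglucinol formed from this chain has a local mirror plane through C4a, so either ortho hydroxyl can later close ring C to the same flavone.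

## Retrosynthetic reasoning

**13 to 11.** Ring C is opened at O1–C2 and the C2=C3 unsaturation is taken back to the alkene of a chalcone, which gives 11. The forward reaction is an oxa-Michael addition to the racemic flavanone 12 followed by dehydrogenation in the same flask. The cut is made here because ring A of 11 is symmetric about the C4a axis, so ring closure has no regiochemical question. C6 and C8 are already substituted, so an electrophilic oxidant has no free position on ring A to attack.

**11 to 10.** Ring A is opened at C4a–C8a, between the only ring carbon without oxygen and its neighbour, which gives the open-chain ester 10. C4a is the doubly activated methylene of 10 and C8a its ester carbon, so the forward reaction is an intramolecular Claisen condensation followed by aromatisation. No other cut of ring A pairs a natural carbon nucleophile with a carbonyl at the right oxidation level and keeps all five oxygens in place. The gain is that the whole OH/OMe pattern of ring A is written into an acyclic chain and needs no protecting group and no methylation on the ring.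

**10 to 5 and 8.** The chain is cut at C4a–C4. C4a is the terminal methyl of the diketo ester 5, the last and most reactive site of its trienolate 9, and C4 is delivered as the cinnamoyl Weinreb amide 8. The amide gives 1,2-addition, holds the adduct as a chelate until work-up and so avoids a second addition and the need for excess polyanion.

**8 to 6 and 7.** The C2=C3 double bond is cut by an olefination between aldehyde 6 and phosphonate 7, which sets the E geometry and brings in C3 and C4.

**5 to 2 and 3.** The C6–C5 bond is cut. C6 is the γ-carbon of keto ester 2, reached through its dienolate 4, and C5 with C4a comes from the acetyl group of 3. γ-Acylation of a β-keto ester dianion is the standard way to extend such a chain by two carbons.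

**2 to two molecules of 1.** The C8–C7 bond is cut by a Claisen self-condensation of 1. Both methoxy-bearing carbons and both of their oxygenated neighbours come from the same two-carbon ester, which is why the alternating pattern costs nothing.

## Alternatives that were turned down

**Alternative 1: carbon monoxide as C4.** The disconnection cuts C4a–C4 and C4–C3, and C4 is supplied by carbon monoxide. The iodide 1-iodo-3,5-dimethoxy-2,4,6-tris(methoxymethoxy)benzene A2 and the alkyne 1-ethynyl-2,3-dimethoxybenzene A3 would be joined with carbon monoxide by a palladium catalyst such as PdCl2(PPh3)2. This would give the ynone 1-[3,5-dimethoxy-2,4,6-tris(methoxymethoxy)phenyl]-3-(2,3-dimethoxyphenyl)prop-2-yn-1-one A1. Acid would then remove the three acetals of A1 and ring C would close.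

- For it: the union is convergent, A2 is symmetric, A3 is a simple terminal alkyne, and all intermediates are neutral and isolable. A1 already has the oxidation level of C2–C3, so no oxidant is needed at the end. On these points it is stronger than the chosen route, which works through polyanions and needs a final dehydrogenation.
- Against it: the iodine of A2 sits between two ortho acetal ethers on a very electron-rich ring. Oxidative addition to zerovalent palladium should be slow, the hindered aroylpalladium intermediate can lose carbon monoxide again, and direct coupling of A2 with A3 without carbonyl insertion would compete. Ring closure after deprotection of A1 can also go 5-exo-dig to an aurone. Above all, A2 has to be made by stepwise oxygenation of an arene with three protecting groups put on and taken off, so the OH/OMe problem is moved, not solved.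
- Comparison: the chosen route is shorter and builds the pattern from methoxyacetate without any protecting group. In exchange it accepts more reactive intermediates.

**Alternative 2: ring A grown on a pyranone by squarate ring expansion.** The disconnection cuts C8–C8a in the key step, and C4a–C5 earlier by adding a metallated pyranone to a squarate. Heating 4-[6-(2,3-dimethoxyphenyl)-4-oxo-4H-pyran-3-yl]-4-hydroxy-3-methoxy-2-(propan-2-yloxy)cyclobut-2-en-1-one A5 would open the four-membered ring to a dienylketene. This would close onto the pyranone and tautomerise to 2-(2,3-dimethoxyphenyl)-5,8-dihydroxy-6-methoxy-7-(propan-2-yloxy)chromen-4-one A4.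

- For it: the ring forms under neutral thermal conditions, the order of the four oxygens is programmed by the order of additions to the squarate, and ring B and ring C are in place early. In tolerance of functional groups it is at least as strong as a Claisen closure in methoxide.
- Against it: the rearrangement by its nature gives a 5,8-hydroquinone. From A4 the target's C8 methoxy and C7 hydroxyl must be reached by methylating O8 beside the free 5-OH and cleaving the isopropyl ether selectively, two corrective steps. A4 is air-sensitive. The 3-metallated 4-pyranone needed to make A5 is prone to ring opening and conjugate addition, and the unsymmetrical squarate has to be made and attacked at the right carbonyl.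
- Comparison: the chosen route gives the correct OH/OMe pattern directly at the ring-forming step and is several steps shorter.

**Alternative 3: acylquinone oxa-Michael closure.** The disconnection cuts O1–C8a. In 1-[4-(benzyloxy)-5-methoxy-3,6-dioxocyclohexa-1,4-dien-1-yl]-3-(2,3-dimethoxyphenyl)propane-1,3-dione A7 the enol oxygen of the diketone would add to the unsubstituted quinone carbon. Tautomerisation would give 7-(benzyloxy)-2-(2,3-dimethoxyphenyl)-5,8-dihydroxy-6-methoxychromen-4-one A6.

- For it: acylquinones are excellent acceptors, the closure is intramolecular and mild, and the quinone carries the oxidation level, so ring C forms as a chromone without a separate oxidant. This is a point on which it is stronger than the chosen route.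
- Against it: A7 is a highly electrophilic quinone with two vinylogous ester groups that nucleophiles can displace. Its preparation requires oxidising an arene that carries an enolisable diketone. The central diketone carbon can attack the quinone in place of oxygen. A6 is again a 5,8-hydroquinone that needs O8 methylation and debenzylation. The four ring A oxygens still have to be differentiated on an aromatic precursor.
- Comparison: the chosen route avoids the quinone, the protecting group and the late methylation. Its one comparable risk sits in a single ring-forming step.

Key step: step 5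

## Route

**Step 1**
Reactants: 1 methyl methoxyacetate (two molecules)
Product: 2 methyl 2,4-dimethoxy-3-oxobutanoate
Conditions: NaH (0.55 equiv), THF, reflux; then 1 M HCl, 0 °C
Reagents that add atoms: none
Why: Claisen self-condensation; the ester enolate of 1 acylates a second molecule and the equilibrium is drawn forward by deprotonation of the β-keto ester formed.

**Step 2**
Reactants: 2 methyl 2,4-dimethoxy-3-oxobutanoate; 3 N-methoxy-N-methylacetamide
Product: 5 methyl 2,4-dimethoxy-3,5-dioxohexanoate, via dilithium dienolate 4 (not isolated)
Conditions: LiN(iPr)2 (2.2 equiv), THF, −78 to 0 °C; then 3, −78 to −20 °C; 1 M HCl, 0 °C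
Reagents that add atoms: none
Why: γ-Acylation of a β-keto ester dianion with a Weinreb amide; the second-formed carbanion at the CH(OMe) terminus of 4 is the more nucleophilic site, and the chelated tetrahedral adduct survives until the cold acidic quench, so the diketo ester forms only on work-up and is used promptly.

**Step 3**
Reactants: 6 2,3-dimethoxybenzaldehyde; 7 diethyl {2-[methoxy(methyl)amino]-2-oxoethyl}phosphonate
Product: 8 (E)-3-(2,3-dimethoxyphenyl)-N-methoxy-N-methylprop-2-enamide
Conditions: LiCl, DBU, MeCN, 23 °C
Reagents that add atoms: none
Why: Horner–Wadsworth–Emmons olefination under Masamune–Roush conditions; the stabilised amide phosphonate gives the E alkene with an aryl aldehyde.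

**Step 4**
Reactants: 5 methyl 2,4-dimethoxy-3,5-dioxohexanoate; 8 (E)-3-(2,3-dimethoxyphenyl)-N-methoxy-N-methylprop-2-enamide
Product: 10 methyl (E)-9-(2,3-dimethoxyphenyl)-2,4-dimethoxy-3,5,7-trioxonon-8-enoate, via trilithium trienolate 9 (not isolated)
Conditions: LiN(iPr)2 (3.1 equiv), THF, −78 to 0 °C; then 8, −78 to 0 °C; 1 M HCl, 0 °C
Reagents that add atoms: none
Why: Terminal acylation of a 3,5-diketo ester trianion with a Weinreb amide; the last-formed methyl-derived carbanion of 9 adds 1,2 to the cinnamoyl amide, a hard acceptor and poor Michael partner, and the stable adduct prevents proton exchange with the product. Crude 10 is carried on without purification.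

**Step 5**
Reactants: 10 methyl (E)-9-(2,3-dimethoxyphenyl)-2,4-dimethoxy-3,5,7-trioxonon-8-enoate
Product: 11 (E)-3-(2,3-dimethoxyphenyl)-1-(2,4,6-trihydroxy-3,5-dimethoxyphenyl)prop-2-en-1-one
Conditions: Mg(OMe)2 (4 equiv), MeOH, 25 to 65 °C, Ar; then 1 M HCl, 0 °C
Reagents that add atoms: none
Why: Mg(OMe)2 turns 10 into a magnesium polyenolate in which the C4/C5 diketone is a six-membered chelate with C4a as its nucleophilic carbon, while magnesium bound to the C7 oxygen and the ester carbonyl activates C8a and folds the chain. C4a adds to the ester carbon C8a, methoxide leaves, and the resulting 2-acylcyclohexane-1,3,5-trione enolises three times to the phloroglucinol, which makes the sequence irreversible. The closest known reaction type is the biomimetic Claisen cyclisation of 3,5,7-triketo esters to acylphloroglucinols under Mg(OMe)2, of which the two α-methoxy groups and the styryl ketone are the extension. Ring A closes in a 6-exo-trig mode at the ester carbonyl, allowed for the enolate in either its enolendo (C4a=C5) or enolexo (C4a=C4) form. No stereocentre is formed, since the epimeric centres C6 and C8 become aromatic carbons and the E alkene C2=C3 is not touched. The step needs Claisen closure to win over aldol closure of C8 onto the C4 ketone, lactonisation of the C5 enol oxygen onto C8a, and conjugate addition to C2. The aldol adduct would carry methoxy and ester groups on one ring carbon and cannot become an arene, so it reverts, the pyranone is reopened by methoxide, and the C4 carbonyl, held as a chelated enolate, is a poor aldol acceptor and a poor Michael activator. Only the Claisen product leaves these equilibria, by aromatisation, and any 12 formed from 11 on work-up is carried along, since step 6 passes through it.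

**Step 6**
Reactants: 11 (E)-3-(2,3-dimethoxyphenyl)-1-(2,4,6-trihydroxy-3,5-dimethoxyphenyl)prop-2-en-1-one
Product: 13 2-(2,3-dimethoxyphenyl)-5,7-dihydroxy-6,8-dimethoxy-4H-chromen-4-one (the target), via flavanone 12 (not isolated)
Conditions: I2 (10 mol %), DMSO, 120 °C
Reagents that add atoms: none
Why: Iodine-catalysed oxidative cyclisation of a 2'-hydroxychalcone; an ortho hydroxyl (both are equivalent) adds to C2 to give racemic 12, which is iodinated at C3 and loses HI, and DMSO reoxidises HI to I2. C6 and C8 carry methoxy groups, so ring A has no free position for iodination.

## Compound list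

1 | methyl methoxyacetate | COCC(=O)OC | starting material
2 | methyl 2,4-dimethoxy-3-oxobutanoate (racemic) | COCC(=O)C(OC)C(=O)OC | intermediate
3 | N-methoxy-N-methylacetamide | CC(=O)N(C)OC | starting material
4 | dilithium dienolate of 2 (not isolated) | [Li+].[Li+].COC=C([O-])C(OC)=C([O-])OC | intermediate
5 | methyl 2,4-dimethoxy-3,5-dioxohexanoate (epimers and enol forms) | CC(=O)C(OC)C(=O)C(OC)C(=O)OC | intermediate
6 | 2,3-dimethoxybenzaldehyde | COc1cccc(C=O)c1OC | starting material
7 | diethyl {2-[methoxy(methyl)amino]-2-oxoethyl}phosphonate | CCOP(=O)(CC(=O)N(C)OC)OCC | starting material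
8 | (E)-3-(2,3-dimethoxyphenyl)-N-methoxy-N-methylprop-2-enamide | COc1cccc(/C=C/C(=O)N(C)OC)c1OC | intermediate
9 | trilithium trienolate of 5 (not isolated) | [Li+].[Li+].[Li+].C=C([O-])C(OC)=C([O-])C(OC)=C([O-])OC | intermediate
10 | methyl (E)-9-(2,3-dimethoxyphenyl)-2,4-dimethoxy-3,5,7-trioxonon-8-enoate (epimers and enol forms) | COC(=O)C(OC)C(=O)C(OC)C(=O)CC(=O)/C=C/c1cccc(OC)c1OC | intermediate
11 | (E)-3-(2,3-dimethoxyphenyl)-1-(2,4,6-trihydroxy-3,5-dimethoxyphenyl)prop-2-en-1-one | COc1cccc(/C=C/C(=O)c2c(O)c(OC)c(O)c(OC)c2O)c1OC | intermediate
12 | 2-(2,3-dimethoxyphenyl)-5,7-dihydroxy-6,8-dimethoxy-2,3-dihydro-4H-chromen-4-one (racemic, not isolated) | COc1cccc(C2CC(=O)c3c(O)c(OC)c(O)c(OC)c3O2)c1OC | intermediate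
13 | 2-(2,3-dimethoxyphenyl)-5,7-dihydroxy-6,8-dimethoxy-4H-chromen-4-one (5,7-dihydroxy-6,8,2',3'-tetramethoxyflavone) | COc1cccc(-c2cc(=O)c3c(O)c(OC)c(O)c(OC)c3o2)c1OC | target

## Step count and risks

Total step count: 6. Longest linear sequence: 5 steps (steps 1, 2, 4, 5, 6); step 3 is a one-step side branch.

**Step 5 (key step).**
- Risk: loss of the open chain before the ring closes. The two α-methoxy groups make C4a approach a more crowded ester and may slow the closure. During that time methoxide, the C5 enolate oxygen or the C6 carbon can add to C2 of the styryl ketone, and methoxide can cleave the chain by retro-Claisen attack at the C7 ketone, which lies between two methoxy-bearing carbons and is the least enolised carbonyl. The styryl ketone is the one group that the known closures of this type do not carry.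
- Fallback: move the styryl unit out of the cyclisation substrate. Setting out from 5, its trienolate 9 is acylated with 3 in place of 8 to give methyl 2,4-dimethoxy-3,5,7-trioxooctanoate F1. Under Mg(OMe)2 in methanol F1 closes to 1-(2,4,6-trihydroxy-3,5-dimethoxyphenyl)ethan-1-one F2. The polylithium salt of F2, made with LiN(SiMe3)2 (5 equiv) in THF at −78 °C, is C-acylated by commercial 2,3-dimethoxybenzoyl chloride to give 1-(2,3-dimethoxyphenyl)-3-(2,4,6-trihydroxy-3,5-dimethoxyphenyl)propane-1,3-dione F3. Warm H2SO4 in acetic acid cyclodehydrates F3, and the fallback comes back to the route at 13, with no need for step 6.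

**Step 4.**
- Risk: incomplete third deprotonation. The first two enolate carbons of 5 carry methoxy groups and the terminal methyl may be metallated only in part. Lithium amide left over would then add to 8 in conjugate fashion, and 5 can lactonise before it is fully metallated.
- Fallback: use the lactone on purpose. Setting out from 5, DBU in toluene closes it to 4-hydroxy-3,5-dimethoxy-6-methyl-2H-pyran-2-one F4, in which C8 and C6 are locked as sp2 carbons. The dianion of F4, made with LiN(iPr)2 (2 equiv) and metallated at the hydroxyl and the 6-methyl group, is acylated by 8 to give 6-[(E)-4-(2,3-dimethoxyphenyl)-2-oxobut-3-en-1-yl]-4-hydroxy-3,5-dimethoxy-2H-pyran-2-one F5. Under the conditions of step 5 methoxide opens the lactone of F5 to 10 in the flask, and the fallback comes back to the route at 11.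

**Step 2.**
- Risk: proton transfer from the acetyl group of 3 to the strongly basic γ-carbanion of 4, which returns 2 and uses up the acyl donor; and ring closure of 5 to a pyranone if the work-up is not kept cold and brief.
- Fallback: replace acyl transfer by aldol addition and oxidation. Setting out from 2, its dienolate 4 adds to acetaldehyde at −78 °C, which is faster than proton transfer, to give methyl 5-hydroxy-2,4-dimethoxy-3-oxohexanoate F6. Oxidation of the secondary alcohol of F6 with 2-iodoxybenzoic acid in ethyl acetate comes back to the route at 5.

**Step 6.**
- Risk: oxidative degradation of the electron-rich ring A, partial O-demethylation by HI at 120 °C, or stalling at the flavanone stage.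
- Fallback: an ionic bromination and elimination on a deactivated ring. Setting out from 11, NaOAc in refluxing ethanol closes it to 12, which is isolated. Acetic anhydride, pyridine and DMAP give 2-(2,3-dimethoxyphenyl)-6,8-dimethoxy-4-oxo-3,4-dihydro-2H-chromene-5,7-diyl diacetate F7. Phenyltrimethylammonium tribromide in THF brominates the ketone α-carbon of F7 to give 3-bromo-2-(2,3-dimethoxyphenyl)-6,8-dimethoxy-4-oxo-3,4-dihydro-2H-chromene-5,7-diyl diacetate F8. K2CO3 in methanol eliminates HBr from F8 and removes both acetates, and the fallback comes back to the route at 13.

## Further compounds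

F1 | step 5 | methyl 2,4-dimethoxy-3,5,7-trioxooctanoate | CC(=O)CC(=O)C(OC)C(=O)C(OC)C(=O)OC
F2 | step 5 | 1-(2,4,6-trihydroxy-3,5-dimethoxyphenyl)ethan-1-one | CC(=O)c1c(O)c(OC)c(O)c(OC)c1O
F3 | step 5 | 1-(2,3-dimethoxyphenyl)-3-(2,4,6-trihydroxy-3,5-dimethoxyphenyl)propane-1,3-dione | COc1cccc(C(=O)CC(=O)c2c(O)c(OC)c(O)c(OC)c2O)c1OC
F4 | step 4 | 4-hydroxy-3,5-dimethoxy-6-methyl-2H-pyran-2-one | Cc1oc(=O)c(OC)c(O)c1OC
F5 | step 4 | 6-[(E)-4-(2,3-dimethoxyphenyl)-2-oxobut-3-en-1-yl]-4-hydroxy-3,5-dimethoxy-2H-pyran-2-one | COc1cccc(/C=C/C(=O)Cc2oc(=O)c(OC)c(O)c2OC)c1OC
F6 | step 2 | methyl 5-hydroxy-2,4-dimethoxy-3-oxohexanoate (mixture of diastereomers) | CC(O)C(OC)C(=O)C(OC)C(=O)OC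
F7 | step 6 | 2-(2,3-dimethoxyphenyl)-6,8-dimethoxy-4-oxo-3,4-dihydro-2H-chromene-5,7-diyl diacetate (racemic) | COc1cccc(C2CC(=O)c3c(OC(C)=O)c(OC)c(OC(C)=O)c(OC)c3O2)c1OC
F8 | step 6 | 3-bromo-2-(2,3-dimethoxyphenyl)-6,8-dimethoxy-4-oxo-3,4-dihydro-2H-chromene-5,7-diyl diacetate (racemic, mixture of diastereomers) | COc1cccc(C2Oc3c(OC)c(OC(C)=O)c(OC)c(OC(C)=O)c3C(=O)C2Br)c1OC
A1 | alternative 1 | 1-[3,5-dimethoxy-2,4,6-tris(methoxymethoxy)phenyl]-3-(2,3-dimethoxyphenyl)prop-2-yn-1-one | COCOc1c(C(=O)C#Cc2cccc(OC)c2OC)c(OCOC)c(OC)c(OCOC)c1OC
A2 | alternative 1 | 1-iodo-3,5-dimethoxy-2,4,6-tris(methoxymethoxy)benzene | COCOc1c(I)c(OCOC)c(OC)c(OCOC)c1OC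
A3 | alternative 1 | 1-ethynyl-2,3-dimethoxybenzene | C#Cc1cccc(OC)c1OC
A4 | alternative 2 | 2-(2,3-dimethoxyphenyl)-5,8-dihydroxy-6-methoxy-7-(propan-2-yloxy)chromen-4-one | COc1cccc(-c2cc(=O)c3c(O)c(OC)c(OC(C)C)c(O)c3o2)c1OC
A5 | alternative 2 | 4-[6-(2,3-dimethoxyphenyl)-4-oxo-4H-pyran-3-yl]-4-hydroxy-3-methoxy-2-(propan-2-yloxy)cyclobut-2-en-1-one (racemic) | COC1=C(OC(C)C)C(=O)C1(O)c1coc(-c2cccc(OC)c2OC)cc1=O
A6 | alternative 3 | 7-(benzyloxy)-2-(2,3-dimethoxyphenyl)-5,8-dihydroxy-6-methoxychromen-4-one | COc1cccc(-c2cc(=O)c3c(O)c(OC)c(OCc4ccccc4)c(O)c3o2)c1OC
A7 | alternative 3 | 1-[4-(benzyloxy)-5-methoxy-3,6-dioxocyclohexa-1,4-dien-1-yl]-3-(2,3-dimethoxyphenyl)propane-1,3-dione | COc1cccc(C(=O)CC(=O)C2=CC(=O)C(OCc3ccccc3)=C(OC)C2=O)c1OC
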